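**Plan**
1. Numbering: chain carbons C1 (lactone C=O) to C14 (benzylic CH2); O1 is the lactone ring oxygen. C3 carries two oxygens, so the 1,2-dioxane/γ-lactone bicycle is read as the hydroperoxide adduct of a 5,5-disubstituted tetronic acid (C3 = masked ketone).
2. Cuts: C3–OO (hemiketal); O1–C4 (lactone alkyl C–O, with the C3 oxygen traced back to a C3–C4 epoxide); C2–C3 and C4–CH3 (alkyne carboboration and coupling); C6–OO (oxetane perhydrolysis); C5=C6 and C8–C9.
3. Forward: chain with C8 → tertiary hydroperoxide at C6 → E-homoallylic alcohol → C3–C4 epoxide → lactone ring by carboxyl attack at C4 → C3 ketone → desilylation, after which the hydroperoxide closes the 1,2-dioxane ring last.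
4. Stereochemistry: C8 from a ligand-controlled conjugate addition; C6 from Sharpless epoxidation and invertive H2O2 opening of an oxetane; C4 from a ligand-controlled vanadium epoxidation and invertive lactonisation; C3 from the enforced cis ring fusion.

Key step: step 16

Assumption: the free hydroperoxy tetronic acid 29 rests as the cis-fused peroxy-hemiketal, the form in which the target itself exists. Where a ligand is described as "the enantiomer that gives" a stated configuration, its sense has not been assigned here and would be fixed on a model substrate.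

Step 1
Reactants: 1 5-chloropent-1-yne; 2 benzyl bromide
Product: 4 [(2E)-6-chloro-3-methylhex-2-en-1-yl]benzene, via alkenylalane 3 (not isolated)
Conditions: Me3Al (2 equiv), Cp2ZrCl2 (0.25 equiv), CH2Cl2, 0 °C to rt; then 2, Pd(PPh3)4 (3 mol %), THF, rt
Reagents that add atoms: trimethylaluminium, C[Al](C)C
Why: Zirconium-catalysed syn-carboalumination puts methyl on the internal and aluminium on the terminal alkyne carbon, and Negishi coupling of the alkenylalane with the benzyl bromide goes with retention, so only the E trisubstituted alkene should form while the alkyl chloride stays inert.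

Step 2
Reactants: 4 [(2E)-6-chloro-3-methylhex-2-en-1-yl]benzene; 5 (3E)-pent-3-en-2-one
Product: 7 (4R,8E)-4,8-dimethyl-10-phenyldec-8-en-2-one, via Grignard reagent 6 (not isolated)
Conditions: Mg, Et2O, reflux; then 5, CuBr·SMe2 (5 mol %), Josiphos-type ferrocenyl diphosphine (6 mol %, the enantiomer that gives 4R), tBuOMe, −75 °C; aq. NH4Cl
Reagents that add atoms: none
Why: Copper-catalysed asymmetric conjugate addition of a primary alkylmagnesium halide to an acyclic methyl enone is 1,4-selective, and the diphosphine–copper complex selects the enone face, which sets C8 as R.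

Step 3
Reactants: 7 (4R,8E)-4,8-dimethyl-10-phenyldec-8-en-2-one
Product: 9 [(2E,7R)-3,7-dimethyldec-2-en-9-yn-1-yl]benzene, via enol phosphate 8 (not isolated)
Conditions: LiN(iPr)2 (1.1 equiv), THF, −78 °C; ClP(O)(OEt)2; then LiN(iPr)2 (2.3 equiv), −78 °C to rt
Reagents that add atoms: none
Why: The one-flask conversion of a methyl ketone into a terminal alkyne (kinetic enolate, enol phosphate, base-induced elimination) should apply, and C8, being β to the carbonyl, cannot epimerise.

Step 4
Reactants: 9 [(2E,7R)-3,7-dimethyldec-2-en-9-yn-1-yl]benzene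
Product: 11 (2E,5R,9E)-3,5,9-trimethyl-11-phenylundeca-2,9-dien-1-ol, via alkenylalane 10 (not isolated)
Conditions: Me3Al (2 equiv), Cp2ZrCl2 (0.25 equiv), CH2Cl2, rt; n-BuLi, THF, −78 °C; (CH2O)n, rt
Reagents that add atoms: trimethylaluminium, C[Al](C)C; formaldehyde (as paraformaldehyde), C=O
Why: A second zirconium-catalysed carboalumination followed by hydroxymethylation of the alkenylalanate gives the (E)-3-methylalk-2-en-1-ol with geometry fixed by syn addition, and the isolated trisubstituted alkene does not take part.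

Step 5
Reactants: 11 (2E,5R,9E)-3,5,9-trimethyl-11-phenylundeca-2,9-dien-1-ol
Product: 12 {(2S,3S)-3-[(2R,6E)-2,6-dimethyl-8-phenyloct-6-en-1-yl]-3-methyloxiran-2-yl}methanol
Conditions: Ti(OiPr)4 (10 mol %), L-(+)-diethyl tartrate (12 mol %), tBuOOH, 4 Å molecular sieves, CH2Cl2, −20 °C
Reagents that add atoms: tert-butyl hydroperoxide, CC(C)(C)OO
Why: Sharpless asymmetric epoxidation is directed by the allylic hydroxyl, so the remote alkene stays intact, and L-(+)-tartrate delivers oxygen to the same face as with geraniol to give the (2S,3S)-epoxide, which fixes the configuration of the C6–O bond.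

Step 6
Reactants: 12 the (2S,3S)-epoxy alcohol
Product: 13 (3S,5R,9E)-3,5,9-trimethyl-11-phenylundec-9-ene-1,3-diol
Conditions: NaAlH2(OCH2CH2OMe)2, THF, 0 °C
Reagents that add atoms: none
Why: Intramolecular hydride delivery from the alkoxyaluminate opens the 2,3-epoxy alcohol at C2 (the standard route to 1,3-diols), so the tertiary C–O bond and its configuration are untouched.

Step 7
Reactants: 13 (3S,5R,9E)-3,5,9-trimethyl-11-phenylundec-9-ene-1,3-diol
Product: 15 (2S)-2-[(2R,6E)-2,6-dimethyl-8-phenyloct-6-en-1-yl]-2-methyloxetane, via monotosylate 14 (not isolated)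
Conditions: n-BuLi (1.0 equiv), THF, 0 °C; TsCl (1.0 equiv); n-BuLi (1.0 equiv), 0 to 60 °C
Reagents that add atoms: none
Why: The primary alkoxide is sulfonylated selectively and the tertiary alkoxide then closes the oxetane by a 4-exo-tet Williamson etherification at the primary carbon, which leaves the tertiary stereocentre unchanged.

Step 8
Reactants: 15 the (2S)-oxetane
Product: 16 (3R,5R,9E)-3-hydroperoxy-3,5,9-trimethyl-11-phenylundec-9-en-1-ol
Conditions: H2O2 (anhydrous, in Et2O), TMSOTf (0.2 equiv), Et2O, −78 to 0 °C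
Reagents that add atoms: hydrogen peroxide, OO
Why: Lewis-acid-promoted perhydrolysis of a 2,2-disubstituted oxetane occurs at the tertiary carbon in an SN2-like manner with inversion, so the (S)-oxetane should give the (R)-tertiary hydroperoxide and the primary alcohol.

Step 9
Reactants: 16 the hydroperoxy alcohol
Product: 17 (3R,5R,9E)-3-[(tert-butyldimethylsilyl)peroxy]-3,5,9-trimethyl-11-phenylundec-9-en-1-ol
Conditions: TBSCl (1.05 equiv), Et3N, CH2Cl2, −20 °C
Reagents that add atoms: tert-butyl(chloro)dimethylsilane, CC(C)(C)[Si](C)(C)Cl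
Why: Silylation with a weak amine base and no nucleophilic catalyst favours the far more acidic, α-nucleophilic hydroperoxide over the primary alcohol and gives the silyl peroxide as the protected form.

Step 10
Reactants: 17 the silyl peroxide alcohol
Product: 18 (3R,5R,9E)-3-[(tert-butyldimethylsilyl)peroxy]-3,5,9-trimethyl-11-phenylundec-9-enal
Conditions: Dess–Martin periodinane, NaHCO3, CH2Cl2, 0 °C
Reagents that add atoms: none
Why: Buffered Dess–Martin oxidation converts the primary alcohol into the aldehyde under neutral conditions that leave the silyl peroxide and both alkenes alone.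

Step 11
Reactants: 18 the silylperoxy aldehyde; 19 dimethyl (1-diazo-2-oxopropyl)phosphonate
Product: 20 tert-butyldimethyl{[(4R,6R,10E)-4,6,10-trimethyl-12-phenyldodec-10-en-1-yn-4-yl]peroxy}silane
Conditions: K2CO3, MeOH, 0 °C
Reagents that add atoms: none
Why: Seyferth–Gilbert homologation with the Ohira–Bestmann reagent turns the aldehyde into the terminal alkyne under mild carbonate conditions at low temperature, which should keep β-elimination of the silylperoxy group slow.

Step 12
Reactants: 20 the terminal alkyne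
Product: 21 tert-butyldimethyl{[(1E,4R,6R,10E)-2,4,6,10-tetramethyl-12-phenyl-1-(4,4,5,5-tetramethyl-1,3,2-dioxaborolan-2-yl)dodeca-1,10-dien-4-yl]peroxy}silane
Conditions: CuCl (10 mol %), Xantphos (10 mol %), NaOtBu, B2pin2, MeI, THF, rt
Reagents that add atoms: bis(pinacolato)diboron, CC1(C)OB(OC1(C)C)B1OC(C)(C)C(C)(C)O1; iodomethane, CI
Why: Copper-catalysed carboboration (syn-borylcupration with boron on the terminal carbon, then methylation of the alkenylcopper with retention) gives the trisubstituted alkenylboronate with methyl on C4 and defined geometry, and isolated alkenes do not insert.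

Step 13
Reactants: 21 the alkenylboronate; 22 methyl bromoacetate
Product: 23 methyl (3E,6R,8R,12E)-6-[(tert-butyldimethylsilyl)peroxy]-4,6,8,12-tetramethyl-14-phenyltetradeca-3,12-dienoate
Conditions: Pd(OAc)2 (3 mol %), P(o-tol)3, K3PO4, THF/H2O, rt
Reagents that add atoms: none
Why: Suzuki–Miyaura coupling of the alkenylboronate with the α-bromo ester goes with retention of alkene geometry and gives the (3E)-β,γ-unsaturated ester, and the mild phosphate base limits migration of the double bond into conjugation.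

Step 14
Reactants: 23 the β,γ-unsaturated ester
Product: 24 (3E,6R,8R,12E)-6-[(tert-butyldimethylsilyl)peroxy]-4,6,8,12-tetramethyl-14-phenyltetradeca-3,12-dien-1-ol
Conditions: iBu2AlH (2.2 equiv), CH2Cl2, −78 °C
Reagents that add atoms: none
Why: Low-temperature reduction of the ester with the dialkylaluminium hydride gives the homoallylic alcohol needed as a directing group, and the hindered tertiary silyl peroxide is expected to survive at −78 °C.

Step 15
Reactants: 24 the homoallylic alcohol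
Product: 25 2-[(2S,3S)-3-{(2R,4R,8E)-2-[(tert-butyldimethylsilyl)peroxy]-2,4,8-trimethyl-10-phenyldec-8-en-1-yl}-3-methyloxiran-2-yl]ethan-1-ol
Conditions: VO(OiPr)3 (2 mol %), chiral bis-hydroxamic acid ligand from trans-cyclohexane-1,2-diamine (the enantiomer that gives 3S,4S), cumene hydroperoxide, toluene, 0 °C
Reagents that add atoms: cumene hydroperoxide, CC(C)(OO)c1ccccc1
Why: Vanadium/bis-hydroxamic acid-catalysed asymmetric epoxidation of homoallylic alcohols is hydroxyl-directed, so only the C3=C4 alkene reacts, and the ligand selects the alkene face to give the (3S,4S)-epoxide syn-specifically from the E alkene.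

Step 16
Reactants: 25 the (3S,4S)-epoxy alcohol
Product: 27 (4S,5R)-5-{(2R,4R,8E)-2-[(tert-butyldimethylsilyl)peroxy]-2,4,8-trimethyl-10-phenyldec-8-en-1-yl}-4-hydroxy-5-methyloxolan-2-one, via epoxy acid 26 (not isolated)
Conditions: TEMPO (10 mol %), PhI(OAc)2 (2.2 equiv), MeCN/aq. pH 7 buffer, rt; then camphorsulfonic acid (5 mol %), CH2Cl2, 0 °C
Reagents that add atoms: water, O
Why: TEMPO/PhI(OAc)2 oxidises the primary alcohol through the aldehyde hydrate to carboxylic acid 26 without an electrophilic oxygen-transfer agent, so the epoxide, the silyl peroxide and the remote alkene are not touched. Under mild acid the carboxyl oxygen then attacks the tertiary epoxide carbon C4 from the side opposite to the epoxide oxygen, an SN2-like opening with a loose, cation-like transition state, as in the known acid-mediated conversion of β,γ-epoxy acids into β-hydroxy-γ-lactones. The lactone ring closes in the 5-endo-tet mode, which epoxides tolerate when the distal carbon is tertiary, whereas the alternative 4-exo attack at C3 would give a strained β-lactone at the less substituted carbon. C4 is formed with inversion of the ligand-set epoxide carbon and becomes R with O1 anti to the C3 hydroxyl, while C3 keeps the epoxide oxygen that later becomes the hemiketal oxygen. The step needs regioselectivity (C4 over C3) and stereospecificity (inversion, not a free cation), and the five-membered transition state, the tertiary centre and the neighbouring carboxyl should secure both. One operation thus forms the lactone ring, the quaternary oxygen-bearing stereocentre and the C3 oxygen.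

Step 17
Reactants: 27 the hydroxy lactone
Product: 28 (5R)-5-{(2R,4R,8E)-2-[(tert-butyldimethylsilyl)peroxy]-2,4,8-trimethyl-10-phenyldec-8-en-1-yl}-4-hydroxy-5-methylfuran-2(5H)-one
Conditions: Dess–Martin periodinane, CH2Cl2, rt
Reagents that add atoms: none
Why: Dess–Martin oxidation of the β-hydroxy-γ-lactone gives the 3-oxo lactone, which rests as its enol (the tetronic acid), and the quaternary C4 stereocentre cannot epimerise.

Step 18
Reactants: 28 the silylperoxy tetronic acid
Product: 30 (3R,4aR,7aR)-3-[(2R,6E)-2,6-dimethyl-8-phenyloct-6-en-1-yl]-7a-hydroxy-3,4a-dimethyltetrahydro-3H-furo[3,2-c][1,2]dioxin-6(4H)-one, via hydroperoxide 29 (not isolated)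
Conditions: HF·pyridine, THF, 0 °C
Reagents that add atoms: none
Why: Fluoride cleaves the Si–O bond and the freed tertiary hydroperoxide adds to the C3 carbonyl of the keto tautomer (6-exo-trig hemiketalisation) from the face that carries C5, the only mode that gives the cis-fused bicycle, so C3 is set as R by C4.

**Compound list**
1 | 5-chloropent-1-yne | C#CCCCCl | starting material
2 | benzyl bromide | BrCc1ccccc1 | starting material
3 | [(1E)-5-chloro-2-methylpent-1-en-1-yl]dimethylalumane | C[Al](C)/C=C(\C)CCCCl | intermediate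
4 | [(2E)-6-chloro-3-methylhex-2-en-1-yl]benzene | C/C(=C\Cc1ccccc1)CCCCl | intermediate
5 | (3E)-pent-3-en-2-one | C/C=C/C(C)=O | starting material
6 | [(4E)-4-methyl-6-phenylhex-4-en-1-yl]magnesium chloride | C/C(=C\Cc1ccccc1)CCC[Mg]Cl | intermediate
7 | (4R,8E)-4,8-dimethyl-10-phenyldec-8-en-2-one | C/C(=C\Cc1ccccc1)CCC[C@@H](C)CC(C)=O | intermediate
8 | diethyl (4R,8E)-4,8-dimethyl-10-phenyldeca-1,8-dien-2-yl phosphate | C/C(=C\Cc1ccccc1)CCC[C@@H](C)CC(=C)OP(=O)(OCC)OCC | intermediate
9 | [(2E,7R)-3,7-dimethyldec-2-en-9-yn-1-yl]benzene | C/C(=C\Cc1ccccc1)CCC[C@@H](C)CC#C | intermediate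
10 | dimethyl[(1E,4R,8E)-2,4,8-trimethyl-10-phenyldeca-1,8-dien-1-yl]alumane | C/C(=C\Cc1ccccc1)CCC[C@@H](C)C/C(C)=C/[Al](C)C | intermediate
11 | (2E,5R,9E)-3,5,9-trimethyl-11-phenylundeca-2,9-dien-1-ol | C/C(=C\Cc1ccccc1)CCC[C@@H](C)C/C(C)=C/CO | intermediate
12 | {(2S,3S)-3-[(2R,6E)-2,6-dimethyl-8-phenyloct-6-en-1-yl]-3-methyloxiran-2-yl}methanol | C/C(=C\Cc1ccccc1)CCC[C@@H](C)C[C@]1(C)O[C@H]1CO | intermediate
13 | (3S,5R,9E)-3,5,9-trimethyl-11-phenylundec-9-ene-1,3-diol | C/C(=C\Cc1ccccc1)CCC[C@@H](C)C[C@@](O)(C)CCO | intermediate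
14 | (3S,5R,9E)-3-hydroxy-3,5,9-trimethyl-11-phenylundec-9-en-1-yl 4-methylbenzenesulfonate | C/C(=C\Cc1ccccc1)CCC[C@@H](C)C[C@@](O)(C)CCOS(=O)(=O)c1ccc(C)cc1 | intermediate
15 | (2S)-2-[(2R,6E)-2,6-dimethyl-8-phenyloct-6-en-1-yl]-2-methyloxetane | C/C(=C\Cc1ccccc1)CCC[C@@H](C)C[C@@]1(C)CCO1 | intermediate
16 | (3R,5R,9E)-3-hydroperoxy-3,5,9-trimethyl-11-phenylundec-9-en-1-ol | C/C(=C\Cc1ccccc1)CCC[C@@H](C)C[C@](OO)(C)CCO | intermediate
17 | (3R,5R,9E)-3-[(tert-butyldimethylsilyl)peroxy]-3,5,9-trimethyl-11-phenylundec-9-en-1-ol | C/C(=C\Cc1ccccc1)CCC[C@@H](C)C[C@](OO[Si](C)(C)C(C)(C)C)(C)CCO | intermediate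
18 | (3R,5R,9E)-3-[(tert-butyldimethylsilyl)peroxy]-3,5,9-trimethyl-11-phenylundec-9-enal | C/C(=C\Cc1ccccc1)CCC[C@@H](C)C[C@](OO[Si](C)(C)C(C)(C)C)(C)CC=O | intermediate
19 | dimethyl (1-diazo-2-oxopropyl)phosphonate | COP(=O)(OC)C(=[N+]=[N-])C(C)=O | starting material
20 | tert-butyldimethyl{[(4R,6R,10E)-4,6,10-trimethyl-12-phenyldodec-10-en-1-yn-4-yl]peroxy}silane | C/C(=C\Cc1ccccc1)CCC[C@@H](C)C[C@](OO[Si](C)(C)C(C)(C)C)(C)CC#C | intermediate
21 | tert-butyldimethyl{[(1E,4R,6R,10E)-2,4,6,10-tetramethyl-12-phenyl-1-(4,4,5,5-tetramethyl-1,3,2-dioxaborolan-2-yl)dodeca-1,10-dien-4-yl]peroxy}silane | C/C(=C\Cc1ccccc1)CCC[C@@H](C)C[C@](OO[Si](C)(C)C(C)(C)C)(C)C/C(C)=C/B1OC(C)(C)C(C)(C)O1 | intermediate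
22 | methyl bromoacetate | COC(=O)CBr | starting material
23 | methyl (3E,6R,8R,12E)-6-[(tert-butyldimethylsilyl)peroxy]-4,6,8,12-tetramethyl-14-phenyltetradeca-3,12-dienoate | C/C(=C\Cc1ccccc1)CCC[C@@H](C)C[C@](OO[Si](C)(C)C(C)(C)C)(C)C/C(C)=C/CC(=O)OC | intermediate
24 | (3E,6R,8R,12E)-6-[(tert-butyldimethylsilyl)peroxy]-4,6,8,12-tetramethyl-14-phenyltetradeca-3,12-dien-1-ol | C/C(=C\Cc1ccccc1)CCC[C@@H](C)C[C@](OO[Si](C)(C)C(C)(C)C)(C)C/C(C)=C/CCO | intermediate
25 | 2-[(2S,3S)-3-{(2R,4R,8E)-2-[(tert-butyldimethylsilyl)peroxy]-2,4,8-trimethyl-10-phenyldec-8-en-1-yl}-3-methyloxiran-2-yl]ethan-1-ol | C/C(=C\Cc1ccccc1)CCC[C@@H](C)C[C@](OO[Si](C)(C)C(C)(C)C)(C)C[C@]1(C)O[C@H]1CCO | intermediate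
26 | 2-[(2S,3S)-3-{(2R,4R,8E)-2-[(tert-butyldimethylsilyl)peroxy]-2,4,8-trimethyl-10-phenyldec-8-en-1-yl}-3-methyloxiran-2-yl]acetic acid | C/C(=C\Cc1ccccc1)CCC[C@@H](C)C[C@](OO[Si](C)(C)C(C)(C)C)(C)C[C@]1(C)O[C@H]1CC(=O)O | intermediate
27 | (4S,5R)-5-{(2R,4R,8E)-2-[(tert-butyldimethylsilyl)peroxy]-2,4,8-trimethyl-10-phenyldec-8-en-1-yl}-4-hydroxy-5-methyloxolan-2-one | C/C(=C\Cc1ccccc1)CCC[C@@H](C)C[C@](OO[Si](C)(C)C(C)(C)C)(C)C[C@@]1(C)OC(=O)C[C@@H]1O | intermediate
28 | (5R)-5-{(2R,4R,8E)-2-[(tert-butyldimethylsilyl)peroxy]-2,4,8-trimethyl-10-phenyldec-8-en-1-yl}-4-hydroxy-5-methylfuran-2(5H)-one | C/C(=C\Cc1ccccc1)CCC[C@@H](C)C[C@](OO[Si](C)(C)C(C)(C)C)(C)C[C@@]1(C)OC(=O)C=C1O | intermediate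
29 | (5R)-5-[(2R,4R,8E)-2-hydroperoxy-2,4,8-trimethyl-10-phenyldec-8-en-1-yl]-4-hydroxy-5-methylfuran-2(5H)-one | C/C(=C\Cc1ccccc1)CCC[C@@H](C)C[C@](OO)(C)C[C@@]1(C)OC(=O)C=C1O | intermediate
30 | (3R,4aR,7aR)-3-[(2R,6E)-2,6-dimethyl-8-phenyloct-6-en-1-yl]-7a-hydroxy-3,4a-dimethyltetrahydro-3H-furo[3,2-c][1,2]dioxin-6(4H)-one | C/C(=C\Cc1ccccc1)CCC[C@@H](C)C[C@]1(C)C[C@@]2(C)OC(=O)C[C@@]2(O)OO1 | target

**Totals**
Total step count: 18. Longest linear sequence: 18 steps.

**Steps most likely to fail**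

Step 8. The oxetane may open through an ionised pathway, which would erode the configuration at C6, and the Lewis acid may protonate the remote trisubstituted alkene so that hydrogen peroxide adds there as well. Fallback, from epoxy alcohol 12 back to aldehyde 18: perhydrolysis of the epoxide with ethereal H2O2 and catalytic H3PMo12O40 should open it at the tertiary carbon with inversion and give (2S,3R,5R,9E)-3-hydroperoxy-3,5,9-trimethyl-11-phenylundec-9-ene-1,2-diol F1. Chemoselective silylation (TBSCl, Et3N) then gives (2S,3R,5R,9E)-3-[(tert-butyldimethylsilyl)peroxy]-3,5,9-trimethyl-11-phenylundec-9-ene-1,2-diol F2. NaIO4 cleaves the diol to (2R,4R,8E)-2-[(tert-butyldimethylsilyl)peroxy]-2,4,8-trimethyl-10-phenyldec-8-enal F3. A Wittig reaction with Ph3P=CHOMe gives the enol ether tert-butyl{[(3R,5R,9E)-1-methoxy-3,5,9-trimethyl-11-phenylundeca-1,9-dien-3-yl]peroxy}dimethylsilane F4 as an E/Z mixture, and mild aqueous acid hydrolysis should deliver aldehyde 18.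

Step 12. The alkoxide base may strip the silyl group from the peroxide, the copper boryl species may reduce the O–O bond, and borylcupration may be incompletely regioselective. Fallback, from aldehyde 18 back to ester 23 (steps 11 to 13 are bypassed): addition of the zinc homoenolate IZnCH2CH2CO2Me (Me3SiCl, THF) should give methyl (6R,8R,12E)-6-[(tert-butyldimethylsilyl)peroxy]-4-hydroxy-6,8,12-trimethyl-14-phenyltetradec-12-enoate F5 as a mixture of C4 epimers. Dess–Martin oxidation gives methyl (6R,8R,12E)-6-[(tert-butyldimethylsilyl)peroxy]-6,8,12-trimethyl-4-oxo-14-phenyltetradec-12-enoate F6. Kinetic deprotonation at C3 with LiN(SiMe3)2 and trapping with PhNTf2 at −78 °C gives methyl (3Z,6R,8R,12E)-6-[(tert-butyldimethylsilyl)peroxy]-6,8,12-trimethyl-14-phenyl-4-{[(trifluoromethyl)sulfonyl]oxy}tetradeca-3,12-dienoate F7, and Negishi coupling with MeZnCl and Pd(PPh3)4 should give 23 with retention.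

Step 16. The new C3 carbinol may be over-oxidised or the epoxy acid may suffer side reactions while it lactonises only slowly, so that oxidation and ring closure interfere. Fallback, from epoxy alcohol 25 back to lactone 27, with ring closure at the aldehyde oxidation level: buffered Dess–Martin oxidation gives 2-[(2S,3S)-3-{(2R,4R,8E)-2-[(tert-butyldimethylsilyl)peroxy]-2,4,8-trimethyl-10-phenyldec-8-en-1-yl}-3-methyloxiran-2-yl]acetaldehyde F8. Pyridinium p-toluenesulfonate in wet CH2Cl2 lets the aldehyde hydrate open the epoxide at C4 with inversion to the lactol (4S,5R)-5-{(2R,4R,8E)-2-[(tert-butyldimethylsilyl)peroxy]-2,4,8-trimethyl-10-phenyldec-8-en-1-yl}-5-methyloxolane-2,4-diol F9 (anomeric mixture), and selective lactol oxidation (TEMPO, PhI(OAc)2, CH2Cl2) should give 27.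

**Further compounds**
F1 | step 8 | (2S,3R,5R,9E)-3-hydroperoxy-3,5,9-trimethyl-11-phenylundec-9-ene-1,2-diol | C/C(=C\Cc1ccccc1)CCC[C@@H](C)C[C@](OO)(C)[C@@H](O)CO
F2 | step 8 | (2S,3R,5R,9E)-3-[(tert-butyldimethylsilyl)peroxy]-3,5,9-trimethyl-11-phenylundec-9-ene-1,2-diol | C/C(=C\Cc1ccccc1)CCC[C@@H](C)C[C@](OO[Si](C)(C)C(C)(C)C)(C)[C@@H](O)CO
F3 | step 8 | (2R,4R,8E)-2-[(tert-butyldimethylsilyl)peroxy]-2,4,8-trimethyl-10-phenyldec-8-enal | C/C(=C\Cc1ccccc1)CCC[C@@H](C)C[C@](OO[Si](C)(C)C(C)(C)C)(C)C=O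
F4 | step 8 | tert-butyl{[(3R,5R,9E)-1-methoxy-3,5,9-trimethyl-11-phenylundeca-1,9-dien-3-yl]peroxy}dimethylsilane | C/C(=C\Cc1ccccc1)CCC[C@@H](C)C[C@](OO[Si](C)(C)C(C)(C)C)(C)C=COC
F5 | step 12 | methyl (6R,8R,12E)-6-[(tert-butyldimethylsilyl)peroxy]-4-hydroxy-6,8,12-trimethyl-14-phenyltetradec-12-enoate | C/C(=C\Cc1ccccc1)CCC[C@@H](C)C[C@](OO[Si](C)(C)C(C)(C)C)(C)CC(O)CCC(=O)OC
F6 | step 12 | methyl (6R,8R,12E)-6-[(tert-butyldimethylsilyl)peroxy]-6,8,12-trimethyl-4-oxo-14-phenyltetradec-12-enoate | C/C(=C\Cc1ccccc1)CCC[C@@H](C)C[C@](OO[Si](C)(C)C(C)(C)C)(C)CC(=O)CCC(=O)OC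
F7 | step 12 | methyl (3Z,6R,8R,12E)-6-[(tert-butyldimethylsilyl)peroxy]-6,8,12-trimethyl-14-phenyl-4-{[(trifluoromethyl)sulfonyl]oxy}tetradeca-3,12-dienoate | C/C(=C\Cc1ccccc1)CCC[C@@H](C)C[C@](OO[Si](C)(C)C(C)(C)C)(C)C/C(OS(=O)(=O)C(F)(F)F)=C/CC(=O)OC
F8 | step 16 | 2-[(2S,3S)-3-{(2R,4R,8E)-2-[(tert-butyldimethylsilyl)peroxy]-2,4,8-trimethyl-10-phenyldec-8-en-1-yl}-3-methyloxiran-2-yl]acetaldehyde | C/C(=C\Cc1ccccc1)CCC[C@@H](C)C[C@](OO[Si](C)(C)C(C)(C)C)(C)C[C@]1(C)O[C@H]1CC=O
F9 | step 16 | (4S,5R)-5-{(2R,4R,8E)-2-[(tert-butyldimethylsilyl)peroxy]-2,4,8-trimethyl-10-phenyldec-8-en-1-yl}-5-methyloxolane-2,4-diol | C/C(=C\Cc1ccccc1)CCC[C@@H](C)C[C@](OO[Si](C)(C)C(C)(C)C)(C)C[C@@]1(C)OC(O)C[C@@H]1O
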